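**Retrosynthetic overview**
1. Two retro-operations lead from glyinflanin C to a single precursor. These are a retro-[3,3] shift from B-ring C3′ back to O4′ and a retro-metathesis across the pyran C3=C4 bond. The precursor is a dibenzoylmethane with identical O–C(CH3)2–CH=CH2 ethers on A-ring O4 and B-ring O4′ and a vinyl group on A-ring C5.
2. The enabling feature is the quaternary O–C(CH3)2 carbon next to each terminal alkene. On the A ring it sits ortho to the C5 vinyl group, so gem-dimethyl compression favours the six-membered closure. On the B ring it is flanked by the two equivalent free ortho carbons C3′ and C5′. In both places it blocks alkene isomerisation and homodimerisation.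
3. The central CO–CH2 bond comes from a crossed Claisen condensation of the A-ring methyl ketone with the B-ring methyl ester. Each tertiary allyl ether also protects its phenol during this step.
4. Both ethers come from one carbonate reagent by Pd-catalysed reverse prenylation. The C5 vinyl group comes from bromination and Stille coupling of 2,4-dihydroxyacetophenone.
5. Both benzene rings are purchased. The pyran ring is the only ring formed, and it is closed in the last step.

Key step: step 7

Remark: the target has no stereocentre and no stereogenic double bond (the pyran olefin is cis by ring constraint), so it is achiral and needs no enantioselective step; all β-diketones are written as diketo tautomers although they should exist largely as chelated enols.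

**Step 1**
Reactants: 1 2-methylbut-3-en-2-ol
Product: 2 tert-butyl 2-methylbut-3-en-2-yl carbonate
Conditions: n-BuLi (1.05 equiv), THF, 0 °C; Boc2O (1.05 equiv), 0 °C → rt; H2O quench
Reagents that add atoms: di-tert-butyl dicarbonate (Boc2O), CC(C)(C)OC(=O)OC(=O)OC(C)(C)C
Why: In this alkoxide O-acylation (Boc transfer), the lithium alkoxide of the tertiary allylic alcohol attacks Boc2O and the expelled tert-butyl carbonate collapses to CO2 and tert-butoxide, which should leave the mixed carbonate needed as π-allyl precursor in steps 4 and 5.

**Step 2**
Reactants: 3 1-(2,4-dihydroxyphenyl)ethanone (2,4-dihydroxyacetophenone)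
Product: 4 1-(5-bromo-2,4-dihydroxyphenyl)ethanone
Conditions: NBS (1.0 equiv), MeCN, 0 °C → rt
Reagents that add atoms: N-bromosuccinimide (NBS), O=C1CCC(=O)N1Br
Why: In this electrophilic aromatic bromination, C5 is para to the 2-OH, ortho to the 4-OH and much less crowded than C3 between the two oxygens, so one equivalent of NBS should give the 5-bromide.

**Step 3**
Reactants: 4 1-(5-bromo-2,4-dihydroxyphenyl)ethanone
Product: 5 1-(5-ethenyl-2,4-dihydroxyphenyl)ethanone
Conditions: CH2=CHSnBu3 (1.2 equiv), Pd(PPh3)4 (5 mol %), BHT (cat.), PhMe, 100 °C
Reagents that add atoms: tributyl(vinyl)stannane, C=C[Sn](CCCC)(CCCC)CCCC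
Why: The Stille vinylation runs under neutral conditions, so the two free phenols and the methyl ketone are tolerated, it is placed before etherification so that no aryl-palladium species ever sits next to a pendant alkene, and BHT holds back polymerisation of the hydroxystyrene.

**Step 4**
Reactants: 5 1-(5-ethenyl-2,4-dihydroxyphenyl)ethanone; 2 tert-butyl 2-methylbut-3-en-2-yl carbonate
Product: 6 1-[5-ethenyl-2-hydroxy-4-(2-methylbut-3-en-2-yloxy)phenyl]ethanone
Conditions: 2 (1.1 equiv), Pd(PPh3)4 (3 mol %), THF, 0–5 °C
Reagents that add atoms: none
Why: In this Pd(0)-catalysed decarboxylative O-allylation (Tsuji–Trost type reverse prenylation), ionisation of 2 gives the 1,1-dimethyl-π-allyl-palladium cation and tert-butoxide, which deprotonates the more acidic free 4-OH, and the phenoxide should attack the more substituted allyl terminus under kinetic control at low temperature while the 2-OH stays locked in its hydrogen bond to the ketone.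

**Step 5**
Reactants: 7 methyl 4-hydroxybenzoate; 2 tert-butyl 2-methylbut-3-en-2-yl carbonate
Product: 8 methyl 4-(2-methylbut-3-en-2-yloxy)benzoate
Conditions: 2 (1.3 equiv), Pd(PPh3)4 (3 mol %), THF, 0–5 °C
Reagents that add atoms: none
Why: This is the same Pd(0)-catalysed decarboxylative reverse prenylation (Tsuji–Trost type O-allylation) on the single phenol of 7, and low temperature and short contact time should keep the kinetically formed branched ether from re-ionising on palladium.

**Step 6**
Reactants: 6 1-[5-ethenyl-2-hydroxy-4-(2-methylbut-3-en-2-yloxy)phenyl]ethanone; 8 methyl 4-(2-methylbut-3-en-2-yloxy)benzoate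
Product: 9 1-[5-ethenyl-2-hydroxy-4-(2-methylbut-3-en-2-yloxy)phenyl]-3-[4-(2-methylbut-3-en-2-yloxy)phenyl]propane-1,3-dione
Conditions: NaH (4 equiv), THF, 0 → 55 °C; cold 1 M HCl to pH 5–6
Reagents that add atoms: none
Why: In this crossed Claisen condensation, NaH turns 6 into its phenoxide/enolate dianion, whose carbon acylates the non-enolisable ester 8, deprotonation of the β-diketone pulls the equilibrium forward, and both tertiary allyl ethers act as base-stable phenol protection below the temperature at which they rearrange.

**Step 7**
Reactants: 9 1-[5-ethenyl-2-hydroxy-4-(2-methylbut-3-en-2-yloxy)phenyl]-3-[4-(2-methylbut-3-en-2-yloxy)phenyl]propane-1,3-dione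
Product: 12 glyinflanin C, via chromene ether 10 (not isolated), via ortho-dienone 11 (not isolated)
Conditions: Hoveyda–Grubbs II (5 mol %), 1,4-benzoquinone (10 mol %), degassed PhMe (5 mM), Ar sparge, 40 °C; then PhNEt2 (10 vol %), sealed vessel, 140 °C
Reagents that add atoms: none
Why: This is a ring-closing olefin metathesis followed in the same flask by an aromatic Claisen rearrangement: the ruthenium alkylidene loads onto the unhindered C5 vinyl group to give an o-alkoxybenzylidene chelate of the kind present in the catalyst itself, which undergoes intramolecular [2+2] cycloaddition with the neighbouring O–C(CH3)2–CH=CH2 alkene and cycloreversion, forming the pyran C3=C4 bond of 10 and releasing ethene. The closest precedents are the metathesis closure of 2-vinylphenyl allyl ethers to 2H-chromenes for the first stage and the [3,3] shift of aryl 1,1-dimethylallyl ethers to o-prenylphenols for the second. The only ring closed is the six-membered pyran ring, by metathesis with both olefin carbons ending endocyclic, so the cis geometry is enforced by the ring and the closure is helped by the gem-dimethyl effect. No stereocentre remains, because the sp3 carbon of dienone 11 forms as a racemate and is erased by tautomerisation to the phenol. The step needs site selectivity between two identical ethers, and the substrate secures it because only the A-ring ether has an alkene partner within reach, whereas the B-ring alkene next to its quaternary carbon neither homodimerises nor isomerises and finds no partner at 5 mM. It also needs order in time, which the temperature gap secures: metathesis should be complete at 40 °C, well below the onset of the [3,3] shift, so the A-ring ether is locked in the pyran ring before heating, and on the B ring C3′ and C5′ are equivalent, so allyl inversion can give only one prenylphenol and frees the 4′-OH without a deprotection step.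

**Compound list**
1 | 2-methylbut-3-en-2-ol | C=CC(C)(C)O | starting material
2 | tert-butyl 2-methylbut-3-en-2-yl carbonate | C=CC(C)(C)OC(=O)OC(C)(C)C | intermediate
3 | 1-(2,4-dihydroxyphenyl)ethanone | CC(=O)c1ccc(O)cc1O | starting material
4 | 1-(5-bromo-2,4-dihydroxyphenyl)ethanone | CC(=O)c1cc(Br)c(O)cc1O | intermediate
5 | 1-(5-ethenyl-2,4-dihydroxyphenyl)ethanone | CC(=O)c1cc(C=C)c(O)cc1O | intermediate
6 | 1-[5-ethenyl-2-hydroxy-4-(2-methylbut-3-en-2-yloxy)phenyl]ethanone | CC(=O)c1cc(C=C)c(OC(C)(C)C=C)cc1O | intermediate
7 | methyl 4-hydroxybenzoate | COC(=O)c1ccc(O)cc1 | starting material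
8 | methyl 4-(2-methylbut-3-en-2-yloxy)benzoate | COC(=O)c1ccc(OC(C)(C)C=C)cc1 | intermediate
9 | 1-[5-ethenyl-2-hydroxy-4-(2-methylbut-3-en-2-yloxy)phenyl]-3-[4-(2-methylbut-3-en-2-yloxy)phenyl]propane-1,3-dione | C=CC(C)(C)Oc1ccc(cc1)C(=O)CC(=O)c1cc(C=C)c(OC(C)(C)C=C)cc1O | intermediate
10 | 1-(7-hydroxy-2,2-dimethyl-2H-chromen-6-yl)-3-[4-(2-methylbut-3-en-2-yloxy)phenyl]propane-1,3-dione | C=CC(C)(C)Oc1ccc(cc1)C(=O)CC(=O)c1cc2c(cc1O)OC(C)(C)C=C2 | intermediate
11 | 1-(7-hydroxy-2,2-dimethyl-2H-chromen-6-yl)-3-[3-(3-methylbut-2-enyl)-4-oxocyclohexa-1,5-dien-1-yl]propane-1,3-dione (racemic, transient) | CC(C)=CCC1C=C(C=CC1=O)C(=O)CC(=O)c1cc2c(cc1O)OC(C)(C)C=C2 | intermediate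
12 | glyinflanin C, 1-(7-hydroxy-2,2-dimethyl-2H-chromen-6-yl)-3-[4-hydroxy-3-(3-methylbut-2-enyl)phenyl]propane-1,3-dione | CC(C)=CCc1cc(C(=O)CC(=O)c2cc3c(cc2O)OC(C)(C)C=C3)ccc1O | target

Total step count: 7
Longest linear sequence: 5 steps (steps 2, 3, 4, 6 and 7)

**Steps most likely to fail**

Step 7. The enolised β-diketone and the chelated phenol may sequester ruthenium and stall the ring closure. In the hot stage, ruthenium residues or traces of acid may trigger cyclodehydration of the o-hydroxy-β-diketone or cyclisation of the freshly formed prenylphenol. The fallback sets out from 6 and returns at 10. The ring closure is moved to the acetophenone stage, where no β-diketone is present. Treatment of 6 with Grubbs II in CH2Cl2 at 40 °C should give 1-(7-hydroxy-2,2-dimethyl-2H-chromen-6-yl)ethanone F1. Crossed Claisen condensation of F1 with 8 (NaH, THF) should then give 10 as an isolated, ruthenium-free compound. Its [3,3] shift to 12 is run as a separate thermal step in PhNEt2.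

Step 4. Reversible ionisation of the electron-poor aryl ether on palladium may erode the branched selectivity and let the material drift to the linear ether. Alkylation may also spill over to the chelated phenol. The fallback sets out from 5 and returns at 6. Copper-catalysed O-propargylation with 3-chloro-3-methylbut-1-yne (CuCl2 cat., DBU, MeCN, 0 °C) should give 1-[5-ethenyl-2-hydroxy-4-(2-methylbut-3-yn-2-yloxy)phenyl]ethanone F2. This C–O bond forms through a copper allenylidene that offers no linear option. Semihydrogenation over Lindlar catalyst with quinoline, stopped after one equivalent of H2, should give 6, because the terminal alkyne binds the poisoned surface more strongly than the styrene.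

Step 6. Acylation of the dianion by the electron-rich methyl ester may be sluggish. It could then demand temperatures at which a premature [3,3] shift of the A-ring ether or retro-Claisen cleavage sets in. The fallback sets out from 8 and 6 and returns at 9, and it replaces the intermolecular C-acylation by a Baker–Venkataraman sequence. Saponification of 8 (LiOH, THF/H2O, rt) should give 4-(2-methylbut-3-en-2-yloxy)benzoic acid F3. EDC/DMAP esterification of the 2-OH of 6 with F3 should give 2-acetyl-4-ethenyl-5-(2-methylbut-3-en-2-yloxy)phenyl 4-(2-methylbut-3-en-2-yloxy)benzoate F4. KOt-Bu in THF at 0 °C → rt should then bring about the intramolecular O→C acyl transfer to 9.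

**Further compounds**
F1 | step 7 | 1-(7-hydroxy-2,2-dimethyl-2H-chromen-6-yl)ethanone | CC(=O)c1cc2c(cc1O)OC(C)(C)C=C2
F2 | step 4 | 1-[5-ethenyl-2-hydroxy-4-(2-methylbut-3-yn-2-yloxy)phenyl]ethanone | CC(=O)c1cc(C=C)c(OC(C)(C)C#C)cc1O
F3 | step 6 | 4-(2-methylbut-3-en-2-yloxy)benzoic acid | C=CC(C)(C)Oc1ccc(cc1)C(=O)O
F4 | step 6 | 2-acetyl-4-ethenyl-5-(2-methylbut-3-en-2-yloxy)phenyl 4-(2-methylbut-3-en-2-yloxy)benzoate | CC(=O)c1cc(C=C)c(OC(C)(C)C=C)cc1OC(=O)c1ccc(OC(C)(C)C=C)cc1
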